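The route rests on cutting the dioxane ring of the 1,4-benzodioxane across C2–C3 and O1–C8a, which turns C2 and O1 into the carbonyl group of a protected syringaldehyde. The feature used is that C3 carries the aryloxy oxygen O4 and the future CH2OH carbon. At the acid oxidation level C3 is therefore a glycolate enolate carbon, and C8a lies ortho to O4 on ring A. In one flask an auxiliary-controlled syn aldol addition makes C2–C3 with both stereocentres. Palladium-catalysed O-arylation of the new carbinol at the brominated carbon C8a then closes the ring. The precursor is an open-chain N-(2-bromoaryloxy)acetyl oxazolidinone that already carries the stilbene.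

Key step: step 7

Numbering used throughout: O1, C2 (aryl-bearing), C3 (CH2OH-bearing), O4, C4a, C5 (OH), C7 (styryl), C8a. Ring A is the benzo ring and ring B the resorcinol ring.
Assumption: 3-bromo-4,5-dihydroxybenzaldehyde and (4R)-4-benzyl-3-(chloroacetyl)-1,3-oxazolidin-2-one are taken as catalogue compounds.

Step 1
Reactants: 1 3-bromo-4,5-dihydroxybenzaldehyde
Product: 2 3-bromo-4-hydroxy-5-(methoxymethoxy)benzaldehyde
Conditions: NaH (2.2 equiv), DMF, 0 °C; MOMCl (1.0 equiv), 0 °C; aq. NH4Cl
Reagents that add atoms: chloromethyl methyl ether (MOMCl), COCCl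
Why: Regioselective Williamson-type O-alkylation of a catechol dianion, in which the 4-phenoxide is stabilised by the para formyl group and flanked by bromine, so the less stabilised and more nucleophilic 5-phenoxide should take up the single equivalent of MOMCl.

Step 2
Reactants: 2 3-bromo-4-hydroxy-5-(methoxymethoxy)benzaldehyde
Product: 3 2-bromo-4-ethenyl-6-(methoxymethoxy)phenol
Conditions: MePPh3Br, KOtBu (3 equiv each), THF, 0 °C to rt
Reagents that add atoms: methyltriphenylphosphonium bromide, C[P+](c1ccccc1)(c1ccccc1)c1ccccc1.[Br-]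
Why: Wittig methylenation, in which the excess of non-stabilised ylide first deprotonates the phenol and still adds to the deactivated aldehyde as it does with vanillin-type aldehydes, while aryl bromide and MOM ether are inert.

Step 3
Reactants: 4 5-iodobenzene-1,3-diol
Product: 5 1-iodo-3,5-bis(methoxymethoxy)benzene
Conditions: MOMCl, K2CO3, acetone, rt
Reagents that add atoms: chloromethyl methyl ether (MOMCl), COCCl
Why: Williamson-type O-alkylation of both phenols with a very reactive alpha-chloro ether under mild carbonate base.

Step 4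
Reactants: 3 2-bromo-4-ethenyl-6-(methoxymethoxy)phenol; 5 1-iodo-3,5-bis(methoxymethoxy)benzene
Product: 6 4-{(E)-2-[3,5-bis(methoxymethoxy)phenyl]ethenyl}-2-bromo-6-(methoxymethoxy)phenol
Conditions: Pd(OAc)2 (cat.), Bu4NCl, NaHCO3, DMF, 60 °C
Reagents that add atoms: none
Why: Ligand-free Mizoroki–Heck reaction, in which the aryl iodide undergoes oxidative addition far faster than the hindered electron-rich aryl bromide of 3, and syn insertion at the terminal carbon followed by syn beta-hydride elimination gives the (E)-stilbene.

Step 5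
Reactants: 6 stilbene bromophenol; 7 (4R)-4-benzyl-3-(chloroacetyl)-1,3-oxazolidin-2-one
Product: 8 (4R)-4-benzyl-3-{[4-{(E)-2-[3,5-bis(methoxymethoxy)phenyl]ethenyl}-2-bromo-6-(methoxymethoxy)phenoxy]acetyl}-1,3-oxazolidin-2-one
Conditions: K2CO3, NaI (cat.), acetone, 40 °C
Reagents that add atoms: none
Why: Williamson ether synthesis (SN2 at the alpha-halo imide, speeded by in situ Finkelstein exchange), in which the hindered phenoxide should attack the CH2 carbon rather than an imide carbonyl group and the auxiliary stereocentre is untouched.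

Step 6
Reactants: 9 syringaldehyde
Product: 10 3,5-dimethoxy-4-(methoxymethoxy)benzaldehyde
Conditions: MOMCl, K2CO3, acetone, rt
Reagents that add atoms: chloromethyl methyl ether (MOMCl), COCCl
Why: Williamson-type O-alkylation of the acidic para-formyl phenol, which also removes the phenoxide deactivation of the aldehyde before the aldol step.

Step 7
Reactants: 8 aryloxyacetyl imide; 10 3,5-dimethoxy-4-(methoxymethoxy)benzaldehyde
Product: 14 trans-benzodioxane imide (2S,3R), via boron enolate 11 (not isolated), via boron aldolate 12 (not isolated), via syn aldol 13 (not isolated)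
Conditions: Bu2BOTf, Et3N, toluene, −78 to 0 °C; 10, −78 to 0 °C; then in the same flask 8-hydroxyquinoline (1 equiv per boron), K3PO4, Pd(OAc)2 (cat.), 2-(di-tert-butylphosphino)-1,1'-binaphthyl, 60 °C
Reagents that add atoms: none
Why: Soft enolisation of 8 gives the (Z)-dibutylboron enolate 11, which adds to 10 through a closed Zimmerman–Traxler chair (Evans syn glycolate aldol, known for aryloxyacetyl imides) to form C2–C3 as aldolate 12, and 8-hydroxyquinoline then removes boron as an inert chelate and leaves the free carbinol 13. Zerovalent palladium inserts into the C8a–Br bond, K3PO4 deprotonates the bound carbinol, and C–O reductive elimination forms O1–C8a, a Buchwald–Hartwig-type intramolecular aryl etherification that is known to turn 2-(2-bromophenoxy) alcohols into 1,4-benzodioxanes with retention of configuration. The only ring closed is the six-membered dioxane ring, closed by intramolecular O-arylation through a seven-membered aryl palladium alkoxide onto the ring A carbon ortho to O4. C3 is set by the benzyl group of the (R)-auxiliary, which shields one enolate face, and C2 by the chair that places the aryl group of 10 equatorial, so the syn aldol results and, since the arylation touches neither centre, the trans ring with the spatial arrangement of the target. Chemoselectivity rests on 13 holding a single hydroxyl group (at the later diol stage the primary alcohol could close a six-membered ring as well), on the C8a–Br bond being the only carbon–halogen bond, and on the bulky phosphine favouring reductive elimination over beta-hydride elimination. Any stereochemical leak through retro-aldol cleavage gives diastereomers of 14 and not its enantiomer, so chromatography should restore a single isomer.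

Step 8
Reactants: 14 trans-benzodioxane imide
Product: 15 tetrakis-MOM ether of the target, [(2S,3S)-configured primary alcohol]
Conditions: LiBH4, MeOH (2 equiv), THF, 0 °C
Reagents that add atoms: none
Why: Reductive cleavage of the N-acyl oxazolidinone by hydride attack at the exocyclic carbonyl group, which frees the auxiliary and gives the primary alcohol without touching C2, C3, the stilbene or the MOM ethers (the descriptor at C3 changes from R to S by priority only).

Step 9
Reactants: 15 tetrakis-MOM ether of the target
Product: 16 (2S,3S)-7-[(E)-2-(3,5-dihydroxyphenyl)ethenyl]-2-(4-hydroxy-3,5-dimethoxyphenyl)-3-(hydroxymethyl)-2,3-dihydro-1,4-benzodioxin-5-ol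
Conditions: HCl (cat.), MeOH, 40 °C, under argon
Reagents that add atoms: none
Why: Acid-catalysed acetal exchange of the four aryl MOM ethers with methanol, tolerable because 2-aryl-1,4-benzodioxanes of this type withstand Brønsted acid and because any reversible ionisation of C2–O1 would reclose under control of the fixed C3 centre to the more stable trans ring.

Compound list
1 | 3-bromo-4,5-dihydroxybenzaldehyde | O=Cc1cc(O)c(O)c(Br)c1 | starting material
2 | 3-bromo-4-hydroxy-5-(methoxymethoxy)benzaldehyde | O=Cc1cc(OCOC)c(O)c(Br)c1 | intermediate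
3 | 2-bromo-4-ethenyl-6-(methoxymethoxy)phenol | C=Cc1cc(OCOC)c(O)c(Br)c1 | intermediate
4 | 5-iodobenzene-1,3-diol | Oc1cc(O)cc(I)c1 | starting material
5 | 1-iodo-3,5-bis(methoxymethoxy)benzene | COCOc1cc(I)cc(OCOC)c1 | intermediate
6 | 4-{(E)-2-[3,5-bis(methoxymethoxy)phenyl]ethenyl}-2-bromo-6-(methoxymethoxy)phenol | COCOc1cc(/C=C/c2cc(OCOC)c(O)c(Br)c2)cc(OCOC)c1 | intermediate
7 | (4R)-4-benzyl-3-(chloroacetyl)-1,3-oxazolidin-2-one | O=C1OC[C@@H](Cc2ccccc2)N1C(=O)CCl | starting material
8 | (4R)-4-benzyl-3-{[4-{(E)-2-[3,5-bis(methoxymethoxy)phenyl]ethenyl}-2-bromo-6-(methoxymethoxy)phenoxy]acetyl}-1,3-oxazolidin-2-one | O=C1OC[C@@H](Cc2ccccc2)N1C(=O)COc1c(Br)cc(/C=C/c2cc(OCOC)cc(OCOC)c2)cc1OCOC | intermediate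
9 | syringaldehyde (4-hydroxy-3,5-dimethoxybenzaldehyde) | COc1cc(C=O)cc(OC)c1O | starting material
10 | 3,5-dimethoxy-4-(methoxymethoxy)benzaldehyde | COCOc1c(OC)cc(C=O)cc1OC | intermediate
11 | (Z)-dibutylboron enolate of 8 | CCCCB(CCCC)O/C(=C\Oc1c(Br)cc(/C=C/c2cc(OCOC)cc(OCOC)c2)cc1OCOC)N1[C@H](Cc2ccccc2)COC1=O | intermediate
12 | dibutylboron aldolate, (2R,3S)-syn | COCOc1c(OC)cc([C@H](OB(CCCC)CCCC)[C@@H](Oc2c(Br)cc(/C=C/c3cc(OCOC)cc(OCOC)c3)cc2OCOC)C(=O)N2[C@H](Cc3ccccc3)COC2=O)cc1OC | intermediate
13 | (2R,3S)-syn 2-aryloxy-3-aryl-3-hydroxypropanoyl imide | COCOc1c(OC)cc([C@H](O)[C@@H](Oc2c(Br)cc(/C=C/c3cc(OCOC)cc(OCOC)c3)cc2OCOC)C(=O)N2[C@H](Cc3ccccc3)COC2=O)cc1OC | intermediate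
14 | trans-(2S,3R)-2-aryl-1,4-benzodioxane-3-carbonyl imide of (R)-4-benzyloxazolidin-2-one, all phenols as MOM ethers | COCOc1c(OC)cc([C@@H]2Oc3cc(/C=C/c4cc(OCOC)cc(OCOC)c4)cc(OCOC)c3O[C@H]2C(=O)N2[C@H](Cc3ccccc3)COC2=O)cc1OC | intermediate
15 | (2S,3S)-tetrakis-MOM ether of the target with free CH2OH | COCOc1c(OC)cc([C@@H]2Oc3cc(/C=C/c4cc(OCOC)cc(OCOC)c4)cc(OCOC)c3O[C@H]2CO)cc1OC | intermediate
16 | (2S,3S)-7-[(E)-2-(3,5-dihydroxyphenyl)ethenyl]-2-(4-hydroxy-3,5-dimethoxyphenyl)-3-(hydroxymethyl)-2,3-dihydro-1,4-benzodioxin-5-ol | COc1cc([C@@H]2Oc3cc(/C=C/c4cc(O)cc(O)c4)cc(O)c3O[C@H]2CO)cc(OC)c1O | target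

Total step count: 9. Longest linear sequence: 7 steps (1, 2, 4, 5, 7, 8, 9).

Steps most likely to fail

Step 7. In the basic second stage several things may go wrong. The carbinol may undergo retro-aldol cleavage or attack the oxazolidinone carbonyl group. The palladium alkoxide may lose a beta-hydride. The acidic C3–H of the product may allow epimerisation or ring opening by beta-elimination. The fallback sets out from 8 and 10 and comes back at 15. The aldol addition is run alone and worked up with H2O2 to give isolated 13. LiBH4 removes the auxiliary to give the (1S,2S)-1,3-diol F1. TBSCl and imidazole silylate only the primary alcohol to give the primary silyl ether F2. The ring is then closed by the same etherification (Pd(OAc)2, the binaphthyl phosphine, Cs2CO3, toluene, 70 °C). At this stage no carbonyl group is left and retro-aldol cleavage is impossible, and the product is the silylated benzodioxane F3. Bu4NF then gives 15.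

Step 1. The very reactive alkylating agent may show poor regioselectivity between the two phenoxides or alkylate twice. The fallback sets out from 1 and comes back at 2, and it uses the acidity order instead of the nucleophilicity order. Allyl bromide with NaHCO3 in DMF alkylates only the more acidic 4-OH to give 4-(allyloxy)-3-bromo-5-hydroxybenzaldehyde F4. MOMCl and K2CO3 cap the remaining phenol to give 4-(allyloxy)-3-bromo-5-(methoxymethoxy)benzaldehyde F5. Pd(PPh3)4 with morpholine in THF at rt removes the allyl group to give 2.

Step 9. Acid may ionise the benzylic C2–O1 bond with capture by methanol or protonate the electron-rich stilbene and start oligomerisation. Formaldehyde equivalents may also attack ring B. The fallback sets out from 15 and comes back at 16, and it avoids Brønsted acid altogether. Me3SiOTf with 2,2'-bipyridyl in MeCN at 0 °C exchanges each aryl MOM ether for a silyl ether under buffered conditions and silylates the alcohol, giving the pentakis(trimethylsilyl) ether F6. Addition of water at rt then hydrolyses F6 to 16.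

Further compounds
F1 | step 7 | (1S,2S)-2-[4-{(E)-2-[3,5-bis(methoxymethoxy)phenyl]ethenyl}-2-bromo-6-(methoxymethoxy)phenoxy]-1-[3,5-dimethoxy-4-(methoxymethoxy)phenyl]propane-1,3-diol | COCOc1c(OC)cc([C@H](O)[C@H](CO)Oc2c(Br)cc(/C=C/c3cc(OCOC)cc(OCOC)c3)cc2OCOC)cc1OC
F2 | step 7 | 3-O-tert-butyldimethylsilyl ether of F1 | COCOc1c(OC)cc([C@H](O)[C@H](CO[Si](C)(C)C(C)(C)C)Oc2c(Br)cc(/C=C/c3cc(OCOC)cc(OCOC)c3)cc2OCOC)cc1OC
F3 | step 7 | tert-butyldimethylsilyl ether of 15 | COCOc1c(OC)cc([C@@H]2Oc3cc(/C=C/c4cc(OCOC)cc(OCOC)c4)cc(OCOC)c3O[C@H]2CO[Si](C)(C)C(C)(C)C)cc1OC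
F4 | step 1 | 4-(allyloxy)-3-bromo-5-hydroxybenzaldehyde | C=CCOc1c(O)cc(C=O)cc1Br
F5 | step 1 | 4-(allyloxy)-3-bromo-5-(methoxymethoxy)benzaldehyde | C=CCOc1c(OCOC)cc(C=O)cc1Br
F6 | step 9 | pentakis(trimethylsilyl) ether of 16 | COc1cc([C@@H]2Oc3cc(/C=C/c4cc(O[Si](C)(C)C)cc(O[Si](C)(C)C)c4)cc(O[Si](C)(C)C)c3O[C@H]2CO[Si](C)(C)C)cc(OC)c1O[Si](C)(C)C
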